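**Plan**

1. The target is (R)-5-formyl-δ-tocotrienol. The retrosynthesis first removes the C5 formyl group (ortho-formylation of the free 6-phenol, done last), then puts a methyl ether on O6 and re-oxidises C4 to a ketone.
2. The main cut is the bond between the quaternary ring carbon C2 and the first chain carbon C1'. It gives 6-methoxy-2,8-dimethylchromone and homofarnesylmagnesium bromide. The chromone goes back to 4-methoxy-2-methylphenol, the chain to (2E,6E)-farnesol plus one carbon.
3. Enabling feature: C2 carries the ring oxygen O1 and lies β to the benzylic carbon C4 through C3. With C4 as a ketone the pyran ring is a γ-pyranone (O1–C2=C3–C4=O) fused to the benzene ring, and O-silylation makes it an aromatic benzopyrylium ion that is electrophilic at C2.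
4. Forward order: the benzene ring is bought, the pyranone ring is closed in step 2, the chain is joined to C2 in step 8, the helpers (C4 oxygen, O-methyl) are removed in steps 9–11, and the aldehyde is added in step 12.
5. Stereochemistry: the only stereocentre, C2 (R), is set in step 8 by a chiral diphosphine–copper catalyst. The two E double bonds come from farnesol and are never touched.

Key step: step 8

Remark: "homofarnesyl" means (3E,7E)-4,8,12-trimethyltrideca-3,7,11-trien-1-yl; ring atoms carry chroman numbering (O1, C2 to C8a) and chain atoms are counted C1' onward from C2.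
Assumption: the sense of induction in step 8 has to be fixed by experiment; the Ph-BPE enantiomer that delivers the R product is the one used.

**Step 1**
Reactants: 1 4-methoxy-2-methylphenol
Product: 3 1-(2-hydroxy-5-methoxy-3-methylphenyl)ethan-1-one, via aryl acetate 2 (not isolated)
Conditions: AcOH, BF3·OEt2, 90 °C; aq. NaOAc work-up
Reagents that add atoms: acetic acid, CC(=O)O
Why: BF3-promoted O-acetylation and Fries rearrangement (ortho-acylation of a phenol) should place the acetyl group only at the single free position ortho to the hydroxyl, since the para position is blocked by OMe and the other ortho position by CH3, and the boron chelate of the o-hydroxy ketone is the thermodynamic sink.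

**Step 2**
Reactants: 3 1-(2-hydroxy-5-methoxy-3-methylphenyl)ethan-1-one
Product: 5 6-methoxy-2,8-dimethyl-4H-chromen-4-one, via 1,3-diketone 4 (not isolated)
Conditions: NaH, EtOAc, THF, reflux; then conc. HCl (cat.), AcOH, 100 °C
Reagents that add atoms: ethyl acetate, CCOC(C)=O
Why: Crossed Claisen condensation of the phenoxide–enolate of 3 with ethyl acetate gives the 1,3-diketone, and acid-catalysed cyclodehydration (phenol oxygen onto the distal carbonyl, then loss of water) closes the γ-pyranone ring, which is the classical 2-methylchromone synthesis and leaves the aryl methyl ether intact.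

**Step 3**
Reactants: 6 (2E,6E)-farnesol
Product: 7 (2E,6E)-farnesal
Conditions: TEMPO (10 mol%), PhI(OAc)2, CH2Cl2, 0 °C to rt
Reagents that add atoms: none
Why: Oxoammonium (TEMPO/PhI(OAc)2) oxidation of a primary allylic alcohol stops at the enal and should neither isomerise the 2E double bond nor touch the other trisubstituted alkenes.

**Step 4**
Reactants: 7 (2E,6E)-farnesal
Product: 8 (3E,7E)-4,8,12-trimethyltrideca-1,3,7,11-tetraene
Conditions: Ph3PCH3Br, KOtBu, THF, 0 °C
Reagents that add atoms: methyltriphenylphosphonium bromide, C[P+](c1ccccc1)(c1ccccc1)c1ccccc1.[Br-]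
Why: Wittig methylenation with the non-stabilised ylide turns the enal into the terminal 1,3-diene without affecting the E geometry of the adjacent trisubstituted double bond.

**Step 5**
Reactants: 8 (3E,7E)-4,8,12-trimethyltrideca-1,3,7,11-tetraene
Product: 10 (3E,7E)-4,8,12-trimethyltrideca-3,7,11-trien-1-ol (homofarnesol), via B-alkyl-9-BBN 9 (not isolated)
Conditions: 9-BBN, THF, 0 °C to rt; then NaOH, H2O2, 0 °C
Reagents that add atoms: hydrogen peroxide, OO
Why: Hydroboration–oxidation with the bulky dialkylborane should attack only the monosubstituted terminal double bond of the diene, anti-Markovnikov at C1, and leave the three trisubstituted alkenes alone, as in the known one-carbon homologation of geranial to homogeraniol.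

**Step 6**
Reactants: 10 homofarnesol
Product: 11 (3E,7E)-1-bromo-4,8,12-trimethyltrideca-3,7,11-triene (homofarnesyl bromide)
Conditions: CBr4, PPh3, CH2Cl2, 0 °C
Reagents that add atoms: carbon tetrabromide, BrC(Br)(Br)Br
Why: Appel bromination converts the primary homoallylic alcohol into the bromide by SN2 displacement under neutral conditions that leave the triene untouched.

**Step 7**
Reactants: 11 homofarnesyl bromide
Product: 12 homofarnesylmagnesium bromide (titrated ethereal solution, used directly)
Conditions: Mg turnings (I2 activation), Et2O, reflux
Reagents that add atoms: magnesium, [Mg]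
Why: Oxidative insertion of magnesium into the primary C–Br bond gives the Grignard reagent, which as a homoallyl species with a trisubstituted alkene stays in the open-chain form.

**Step 8**
Reactants: 5 6-methoxy-2,8-dimethyl-4H-chromen-4-one; 12 homofarnesylmagnesium bromide
Product: 15 (R)-2-homofarnesyl-6-methoxy-2,8-dimethylchroman-4-one, via benzopyrylium triflate 13 (not isolated), via silyl enol ether 14 (not isolated)
Conditions: 5, TMSOTf, CH2Cl2, rt; then CuBr·SMe2 (5 mol%), Ph-BPE (6 mol%, whichever enantiomer leads to the 2R series), −78 °C, slow addition of 12 in Et2O; then 1 M HCl, THF, 0 °C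
Reagents that add atoms: none
Why: Proposed new method: O-silylation of the chromone carbonyl by TMSOTf converts 5 into the aromatic 4-silyloxybenzopyrylium ion 13, whose C2 is strongly electrophilic, and the chiral alkylcopper(I) species formed from 12 and the diphosphine–CuBr complex adds there (π-complex, Cu(III) σ-alkyl, reductive elimination) to form the C2–C1' bond and the silyl enol ether 14, which dilute acid hydrolyses to 15. The closest known reaction types are the copper/bis(oxazoline)-catalysed alkynylation of 2-alkyl-4-silyloxybenzopyrylium triflates to tetrasubstituted chromanones and the copper/diphosphine-catalysed addition of Grignard reagents to chromones and to silyl- or acyl-activated quinolones and pyridinium ions; the combination of an alkyl Grignard reagent with a 2-alkylbenzopyrylium ion is the new element. No ring is closed, because the pyranone ring made in step 2 is carried through intact. The C2 stereocentre is controlled by the chiral diphosphine on copper, which distinguishes the two faces of the planar C2 of 13, and the ligand enantiomer is chosen to give R. The step needs C2 over C4 attack, which the OSiMe3 group on C4 secures by blocking and deactivating that carbon, and it needs the catalysed pathway to outrun direct Grignard addition, which the low temperature and the slow addition of 12 should secure. Because the product leaves the cycle as a silyl enol ether and not as a metal enolate, it cannot open by β-elimination of the phenoxide and so cannot lose the new stereocentre, and it is inert to excess 12.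

**Step 9**
Reactants: 15 (R)-2-homofarnesyl-6-methoxy-2,8-dimethylchroman-4-one
Product: 16 tosylhydrazone of 15
Conditions: TsNHNH2, PPTS (cat.), EtOH, 60 °C
Reagents that add atoms: p-toluenesulfonyl hydrazide, Cc1ccc(cc1)S(=O)(=O)NN
Why: Condensation of the aryl ketone with tosylhydrazide gives the tosylhydrazone under near-neutral conditions that do not enolise the chromanone, so the C2 stereocentre cannot be lost by ring opening.

**Step 10**
Reactants: 16 tosylhydrazone
Product: 18 (R)-2-homofarnesyl-6-methoxy-2,8-dimethylchroman (δ-tocotrienol methyl ether), via tosylhydrazine 17 (not isolated)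
Conditions: catecholborane, CHCl3, 0 °C to rt; then NaOAc·3H2O, reflux
Reagents that add atoms: none
Why: Tosylhydrazone reduction (Caglioti reaction in its catecholborane variant) adds hydride to C=N, acetate-induced loss of sulfinate gives the benzylic diazene, and this loses N2 to leave CH2 at C4, at temperatures at which catecholborane does not hydroborate trisubstituted alkenes.

**Step 11**
Reactants: 18 δ-tocotrienol methyl ether
Product: 19 (R)-δ-tocotrienol
Conditions: NaSEt, DMF (degassed), 140 °C; aq. HCl work-up
Reagents that add atoms: none
Why: SN2 demethylation of the unhindered aryl methyl ether by ethanethiolate in a dipolar aprotic solvent is base-only chemistry that the chroman ring, the quaternary centre and the unactivated trisubstituted alkenes should tolerate, unlike a Lewis-acid dealkylation.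

**Step 12**
Reactants: 19 (R)-δ-tocotrienol
Product: 21 (R)-5-formyl-δ-tocotrienol (target), via salicyl alcohol 20 (not isolated)
Conditions: MgCl2, Et3N, (CH2O)n, MeCN, reflux; dil. HCl work-up
Reagents that add atoms: formaldehyde (as paraformaldehyde), C=O
Why: Magnesium phenoxide-directed ortho-formylation (Casnati–Skattebøl) delivers formaldehyde to an ortho carbon and oxidises the resulting benzylic alkoxide by hydride transfer to a second formaldehyde, and it should favour C5 over C7 because electrophilic substitution of 8-methylchroman-6-ols is biased toward C5 by bond fixation from the fused dihydropyran ring (Mills–Nixon-type effect), while the mild conditions leave the triene and C2 untouched.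

**Compound list**

1 | 4-methoxy-2-methylphenol | COc1ccc(O)c(C)c1 | starting material
2 | 4-methoxy-2-methylphenyl acetate | COc1ccc(OC(C)=O)c(C)c1 | intermediate (not isolated)
3 | 1-(2-hydroxy-5-methoxy-3-methylphenyl)ethan-1-one | CC(=O)c1cc(OC)cc(C)c1O | intermediate
4 | 1-(2-hydroxy-5-methoxy-3-methylphenyl)butane-1,3-dione | CC(=O)CC(=O)c1cc(OC)cc(C)c1O | intermediate (not isolated)
5 | 6-methoxy-2,8-dimethyl-4H-chromen-4-one | Cc1cc(=O)c2cc(OC)cc(C)c2o1 | intermediate
6 | (2E,6E)-farnesol | CC(C)=CCC/C(C)=C/CC/C(C)=C/CO | starting material
7 | (2E,6E)-farnesal | CC(C)=CCC/C(C)=C/CC/C(C)=C/C=O | intermediate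
8 | (3E,7E)-4,8,12-trimethyltrideca-1,3,7,11-tetraene | CC(C)=CCC/C(C)=C/CC/C(C)=C/C=C | intermediate
9 | 9-homofarnesyl-9-borabicyclo[3.3.1]nonane | CC(C)=CCC/C(C)=C/CC/C(C)=C/CCB1C2CCCC1CCC2 | intermediate (not isolated)
10 | (3E,7E)-4,8,12-trimethyltrideca-3,7,11-trien-1-ol (homofarnesol) | CC(C)=CCC/C(C)=C/CC/C(C)=C/CCO | intermediate
11 | (3E,7E)-1-bromo-4,8,12-trimethyltrideca-3,7,11-triene (homofarnesyl bromide) | CC(C)=CCC/C(C)=C/CC/C(C)=C/CCBr | intermediate
12 | homofarnesylmagnesium bromide | CC(C)=CCC/C(C)=C/CC/C(C)=C/CC[Mg]Br | intermediate (solution, used directly)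
13 | 6-methoxy-2,8-dimethyl-4-(trimethylsilyloxy)chromenylium trifluoromethanesulfonate | Cc1cc(O[Si](C)(C)C)c2cc(OC)cc(C)c2[o+]1.[O-]S(=O)(=O)C(F)(F)F | intermediate (not isolated)
14 | (R)-2-homofarnesyl-6-methoxy-2,8-dimethyl-4-(trimethylsilyloxy)-2H-chromene | CC(C)=CCC/C(C)=C/CC/C(C)=C/CC[C@]1(C)C=C(O[Si](C)(C)C)c2cc(OC)cc(C)c2O1 | intermediate (not isolated)
15 | (R)-2-homofarnesyl-6-methoxy-2,8-dimethylchroman-4-one | CC(C)=CCC/C(C)=C/CC/C(C)=C/CC[C@]1(C)CC(=O)c2cc(OC)cc(C)c2O1 | intermediate
16 | N'-[(R)-2-homofarnesyl-6-methoxy-2,8-dimethylchroman-4-ylidene]-4-methylbenzenesulfonohydrazide (C=N geometry not defined) | CC(C)=CCC/C(C)=C/CC/C(C)=C/CC[C@]1(C)CC(=NNS(=O)(=O)c3ccc(C)cc3)c2cc(OC)cc(C)c2O1 | intermediate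
17 | N'-[(2R,4RS)-2-homofarnesyl-6-methoxy-2,8-dimethylchroman-4-yl]-4-methylbenzenesulfonohydrazide (N-boryl adduct in the flask, both C4 epimers) | CC(C)=CCC/C(C)=C/CC/C(C)=C/CC[C@]1(C)CC(NNS(=O)(=O)c3ccc(C)cc3)c2cc(OC)cc(C)c2O1 | intermediate (not isolated)
18 | (R)-2-homofarnesyl-6-methoxy-2,8-dimethylchroman (δ-tocotrienol methyl ether) | CC(C)=CCC/C(C)=C/CC/C(C)=C/CC[C@]1(C)CCc2cc(OC)cc(C)c2O1 | intermediate
19 | (R)-2-homofarnesyl-2,8-dimethylchroman-6-ol (δ-tocotrienol) | CC(C)=CCC/C(C)=C/CC/C(C)=C/CC[C@]1(C)CCc2cc(O)cc(C)c2O1 | intermediate
20 | (R)-2-homofarnesyl-5-(hydroxymethyl)-2,8-dimethylchroman-6-ol (magnesium salt in the flask) | CC(C)=CCC/C(C)=C/CC/C(C)=C/CC[C@]1(C)CCc2c(CO)c(O)cc(C)c2O1 | intermediate (not isolated)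
21 | (R)-2-homofarnesyl-6-hydroxy-2,8-dimethylchroman-5-carbaldehyde (5-formyl-δ-tocotrienol) | CC(C)=CCC/C(C)=C/CC/C(C)=C/CC[C@]1(C)CCc2c(C=O)c(O)cc(C)c2O1 | target

**Step count**

Total: 12 steps. Longest linear sequence: 10 steps (farnesol 6 to 21, steps 3–12). The chromone branch (steps 1–2) joins at step 8.

**Steps most likely to fail**

Step 8 (carries the label). The direct, uncatalysed addition of the Grignard reagent to the benzopyrylium ion may outrun the copper cycle and erode the enantioselectivity. Attack at C4 or failure of the catalyst to turn over at the fully substituted C2 are the other ways it can go wrong. The fallback uses known chemistry and changes the construction: the chain is brought in as a ketone and the pyranone ring is closed around C2, with the enantiomers separated afterwards. It sets out from acetophenone 3. Kabbe condensation of 3 with commercial (5E,9E)-farnesylacetone (pyrrolidine, toluene, reflux, water separator; enamine aldol condensation followed by intramolecular oxa-Michael addition) gives the racemic chromanone F1. Preparative chromatography on a chiral stationary phase separates the enantiomers. The (S)-chromanone F2 is set aside, and the (R)-enantiomer is compound 15, where the route is rejoined before step 9.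

Step 12. The formylation may show poor site selectivity between C5 and C7, or run on to the dialdehyde. The fallback introduces the carbon at the amine oxidation level and unmasks it stepwise. It sets out from δ-tocotrienol 19. Mannich aminomethylation (morpholine, aq. formaldehyde, EtOH, reflux), which in 8-methylchroman-6-ols is known to go to C5 and uses a bulkier electrophile, gives the Mannich base (R)-5-(morpholin-4-ylmethyl)-δ-tocotrienol F3. As a base, F3 can be freed from unreacted phenol by acid–base extraction, and from any isomer by chromatography, before going on. Heating F3 in acetic anhydride exchanges the amine for acetate and gives the diacetate (R)-5-(acetoxymethyl)-δ-tocotrienol 6-acetate F4. K2CO3 in MeOH removes both acetyl groups and gives salicyl alcohol 20, where the route is rejoined. Compound 20 is then oxidised to 21 with activated MnO2 in CH2Cl2, which touches only the benzylic alcohol.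

Step 10. Hydride transfer to the electron-rich aryl hydrazone may be incomplete, or elimination may compete with reduction. The fallback removes the C4 oxygen through the alcohol and the chromene. It sets out from chromanone 15. NaBH4 in MeOH at 0 °C gives the chroman-4-ol F5 as both C4 epimers. MsCl and Et3N in CH2Cl2, followed by DBU, eliminate the benzylic mesylate to the 2H-chromene F6. Sodium in boiling ethanol reduces only the styrene-type C3=C4 double bond, as is known for chromenes of the tocotrienol series, and gives 18, where the route is rejoined before step 11.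

**Further compounds**

F1 | step 8 | racemic 2-homofarnesyl-6-methoxy-2,8-dimethylchroman-4-one | CC(C)=CCC/C(C)=C/CC/C(C)=C/CCC1(C)CC(=O)c2cc(OC)cc(C)c2O1
F2 | step 8 | (S)-2-homofarnesyl-6-methoxy-2,8-dimethylchroman-4-one | CC(C)=CCC/C(C)=C/CC/C(C)=C/CC[C@@]1(C)CC(=O)c2cc(OC)cc(C)c2O1
F3 | step 12 | (R)-2-homofarnesyl-2,8-dimethyl-5-(morpholin-4-ylmethyl)chroman-6-ol | CC(C)=CCC/C(C)=C/CC/C(C)=C/CC[C@]1(C)CCc2c(CN3CCOCC3)c(O)cc(C)c2O1
F4 | step 12 | (R)-5-(acetoxymethyl)-2-homofarnesyl-2,8-dimethylchroman-6-yl acetate | CC(C)=CCC/C(C)=C/CC/C(C)=C/CC[C@]1(C)CCc2c(COC(C)=O)c(OC(C)=O)cc(C)c2O1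
F5 | step 10 | (2R,4RS)-2-homofarnesyl-6-methoxy-2,8-dimethylchroman-4-ol | CC(C)=CCC/C(C)=C/CC/C(C)=C/CC[C@]1(C)CC(O)c2cc(OC)cc(C)c2O1
F6 | step 10 | (R)-2-homofarnesyl-6-methoxy-2,8-dimethyl-2H-chromene | CC(C)=CCC/C(C)=C/CC/C(C)=C/CC[C@]1(C)C=Cc2cc(OC)cc(C)c2O1
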